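Assumption: the antipode of the chiral triazolium salt that gives the (4R,5R) lactone in step 2 is fixed in a first run (both antipodes are sold). Lignan locants are used beside oxolanone numbering: C7/C8/C9 for the hydroxybenzyl half and C7'/C8'/C9' for the benzyl/carbonyl half.

**Retrosynthetic overview**
- Target ⇐ its bis-benzyl ether (hydrogenolysis) ⇐ an "iso-lactone" (lactone closed on the benzylic C7 oxygen, CH2OSi on C8) by O→O acyl shift, so the target's lactone C–O bond is formed last.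
- Key step: the tertiary C8'–O bond is made on the iso-lactone by reductive α-hydroxylation (H-atom transfer, then O2) of an α-arylidene lactone. The cis C8-CH2OSi and C7-aryl groups block one face, so oxygen enters anti, which is the target's relative configuration after the acyl shift.
- α-Arylidene lactone ⇐ cis-γ-aryl-β-(silyloxymethyl) lactone + O-benzylvanillin (aldol condensation).
- cis-Lactone (C7 and C8 set) ⇐ γ-silyloxy enal + O-benzylvanillin by an enantioselective NHC homoenolate annulation; enal ⇐ cross-metathesis.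
- Ring order: γ-aryl lactone first (annulation), target γ-lactone second (translactonisation).

**Route**

Step 1
Reactants: 1 allyl tert-butyldimethylsilyl ether; 2 (E)-but-2-enal (crotonaldehyde)
Product: 3 (2E)-4-{[tert-butyl(dimethyl)silyl]oxy}but-2-enal
Conditions: Hoveyda–Grubbs II (2 mol%), 2 (4 equiv), CH2Cl2, 40 °C
Reagents that add atoms: none
Why: Olefin cross-metathesis of an allyl ether with an enal gives the conjugated E-enal, driven by loss of volatile propene.

Step 2
Reactants: 3 (2E)-4-{[tert-butyl(dimethyl)silyl]oxy}but-2-enal; 4 4-(benzyloxy)-3-methoxybenzaldehyde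
Product: 5 (4R,5R)-5-[4-(benzyloxy)-3-methoxyphenyl]-4-({[tert-butyl(dimethyl)silyl]oxy}methyl)oxolan-2-one
Conditions: chiral aminoindanol-derived N-mesityl triazolium BF4 (10 mol%), DBU (15 mol%), Ti(OiPr)4 (20 mol%), i-PrOH (20 mol%), 4 (1.5 equiv), CH2Cl2, 0 °C → rt
Reagents that add atoms: none
Why: Proposed new method: cooperative chiral triazolylidene/Ti(IV) homoenolate [3+2] annulation. The carbene turns 3 into a Breslow-type homoenolate whose β-carbon adds to 4 held on Ti(IV); Ti also binds the enol oxygen, giving a closed transition state that places aryl and CH2OTBS cis, while the indane wall of the carbene selects the enal face (sets C4 and C5). The acyl azolium is then O-acylated by the titanium alkoxide, closing the lactone and releasing the carbene. The closest known chemistry is the racemic NHC enal–aldehyde γ-butyrolactone annulation and chiral NHC/Ti(OiPr)4 homoenolate annulations of enones, not yet shown to give high ee with a simple electron-rich aryl aldehyde.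

Step 3
Reactants: 5 (4R,5R)-5-[4-(benzyloxy)-3-methoxyphenyl]-4-({[tert-butyl(dimethyl)silyl]oxy}methyl)oxolan-2-one; 4 4-(benzyloxy)-3-methoxybenzaldehyde
Product: 8 (3E,4R,5R)-3-[4-(benzyloxy)-3-methoxybenzylidene]-5-[4-(benzyloxy)-3-methoxyphenyl]-4-({[tert-butyl(dimethyl)silyl]oxy}methyl)oxolan-2-one, via lithium aldolate 6 (not isolated), via aldol acetate 7 (not isolated)
Conditions: LDA, THF, −78 °C; 4; then Ac2O, −78 → 0 °C; then DBU, 0 °C
Reagents that add atoms: none
Why: Aldol condensation (lithium enolate addition, O-acetylation, E1cB elimination) gives the thermodynamically favoured E-arylidene lactone without touching C4 or C5.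

Step 4
Reactants: 8 (3E,4R,5R)-3-[4-(benzyloxy)-3-methoxybenzylidene]-5-[4-(benzyloxy)-3-methoxyphenyl]-4-({[tert-butyl(dimethyl)silyl]oxy}methyl)oxolan-2-one
Product: 10 (3S,4R,5R)-3-[4-(benzyloxy)-3-methoxybenzyl]-5-[4-(benzyloxy)-3-methoxyphenyl]-4-({[tert-butyl(dimethyl)silyl]oxy}methyl)-3-hydroxyoxolan-2-one, via tertiary hydroperoxide 9 (not isolated)
Conditions: Mn(dpm)3 (10 mol%), PhSiH3 (2 equiv), O2 (1 atm), i-PrOH/CH2Cl2, 0 °C → rt; then P(OEt)3
Reagents that add atoms: dioxygen, O=O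
Why: Mukaiyama–Magnus reductive α-hydroxylation: metal-hydride H-atom transfer to the benzylic alkene carbon gives the tertiary α-lactone radical, which O2 traps on the face anti to the cis C4-CH2OTBS and C5-aryl groups, setting the (3S) quaternary carbinol (C8').

Step 5
Reactants: 10 (3S,4R,5R)-3-[4-(benzyloxy)-3-methoxybenzyl]-5-[4-(benzyloxy)-3-methoxyphenyl]-4-({[tert-butyl(dimethyl)silyl]oxy}methyl)-3-hydroxyoxolan-2-one
Product: 12 (3S,4R)-3-[4-(benzyloxy)-3-methoxybenzyl]-4-{(R)-[4-(benzyloxy)-3-methoxyphenyl](hydroxy)methyl}-3-hydroxyoxolan-2-one, via primary alcohol 11 (not isolated)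
Conditions: TBAF (1.2 equiv), THF, 0 °C → rt; AcOH quench
Reagents that add atoms: none
Why: Fluoride desilylation frees the primary alkoxide, which undergoes intramolecular transesterification (translactonisation) to the less strained lactone on the primary oxygen. No stereocentre is touched, and the benzylated phenols cannot form a quinone methide, so the released C7–OH keeps its configuration.

Step 6
Reactants: 12 (3S,4R)-3-[4-(benzyloxy)-3-methoxybenzyl]-4-{(R)-[4-(benzyloxy)-3-methoxyphenyl](hydroxy)methyl}-3-hydroxyoxolan-2-one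
Product: 13 (3S,4R)-3-hydroxy-3-(4-hydroxy-3-methoxybenzyl)-4-[(R)-hydroxy(4-hydroxy-3-methoxyphenyl)methyl]oxolan-2-one
Conditions: H2 (1 atm), 10% Pd/C, EtOAc, rt, stopped at full conversion
Reagents that add atoms: none
Why: Catalytic hydrogenolysis cleaves the two aryl benzyl ethers, which under neutral conditions at 1 atm is much faster than cleavage of the benzylic C7–OH bond.

**Compound list**

1 | allyl tert-butyldimethylsilyl ether | C=CCO[Si](C)(C)C(C)(C)C | starting material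
2 | (E)-but-2-enal (crotonaldehyde) | C/C=C/C=O | starting material
3 | (2E)-4-{[tert-butyl(dimethyl)silyl]oxy}but-2-enal | O=C/C=C/CO[Si](C)(C)C(C)(C)C | intermediate
4 | 4-(benzyloxy)-3-methoxybenzaldehyde (O-benzylvanillin) | COc1cc(C=O)ccc1OCc1ccccc1 | starting material
5 | (4R,5R)-5-[4-(benzyloxy)-3-methoxyphenyl]-4-({[tert-butyl(dimethyl)silyl]oxy}methyl)oxolan-2-one (cis) | O=C1C[C@H](CO[Si](C)(C)C(C)(C)C)[C@H](c2ccc(OCc3ccccc3)c(OC)c2)O1 | intermediate
6 | lithium aldolate: lithium alkoxide of (4R,5R)-3-{[4-(benzyloxy)-3-methoxyphenyl](hydroxy)methyl}-5-[4-(benzyloxy)-3-methoxyphenyl]-4-({[tert-butyl(dimethyl)silyl]oxy}methyl)oxolan-2-one (epimers at C3 and the carbinol carbon; not isolated) | O=C1C(C([O-])c2ccc(OCc3ccccc3)c(OC)c2)[C@H](CO[Si](C)(C)C(C)(C)C)[C@H](c2ccc(OCc3ccccc3)c(OC)c2)O1.[Li+] | intermediate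
7 | aldol acetate: [4-(benzyloxy)-3-methoxyphenyl][(4R,5R)-5-[4-(benzyloxy)-3-methoxyphenyl]-4-({[tert-butyl(dimethyl)silyl]oxy}methyl)-2-oxooxolan-3-yl]methyl acetate (epimer mixture; not isolated) | O=C1C(C(OC(C)=O)c2ccc(OCc3ccccc3)c(OC)c2)[C@H](CO[Si](C)(C)C(C)(C)C)[C@H](c2ccc(OCc3ccccc3)c(OC)c2)O1 | intermediate
8 | (3E,4R,5R)-3-[4-(benzyloxy)-3-methoxybenzylidene]-5-[4-(benzyloxy)-3-methoxyphenyl]-4-({[tert-butyl(dimethyl)silyl]oxy}methyl)oxolan-2-one | O=C1/C(=C/c2ccc(OCc3ccccc3)c(OC)c2)[C@H](CO[Si](C)(C)C(C)(C)C)[C@H](c2ccc(OCc3ccccc3)c(OC)c2)O1 | intermediate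
9 | tertiary hydroperoxide: (3S,4R,5R)-3-[4-(benzyloxy)-3-methoxybenzyl]-5-[4-(benzyloxy)-3-methoxyphenyl]-4-({[tert-butyl(dimethyl)silyl]oxy}methyl)-3-hydroperoxyoxolan-2-one (not isolated) | O=C1[C@](OO)(Cc2ccc(OCc3ccccc3)c(OC)c2)[C@H](CO[Si](C)(C)C(C)(C)C)[C@H](c2ccc(OCc3ccccc3)c(OC)c2)O1 | intermediate
10 | (3S,4R,5R)-3-[4-(benzyloxy)-3-methoxybenzyl]-5-[4-(benzyloxy)-3-methoxyphenyl]-4-({[tert-butyl(dimethyl)silyl]oxy}methyl)-3-hydroxyoxolan-2-one (benzyl, CH2OTBS and aryl all cis; OH trans) | O=C1[C@](O)(Cc2ccc(OCc3ccccc3)c(OC)c2)[C@H](CO[Si](C)(C)C(C)(C)C)[C@H](c2ccc(OCc3ccccc3)c(OC)c2)O1 | intermediate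
11 | primary alcohol: (3S,4R,5R)-3-[4-(benzyloxy)-3-methoxybenzyl]-5-[4-(benzyloxy)-3-methoxyphenyl]-3-hydroxy-4-(hydroxymethyl)oxolan-2-one (not isolated) | O=C1[C@](O)(Cc2ccc(OCc3ccccc3)c(OC)c2)[C@H](CO)[C@H](c2ccc(OCc3ccccc3)c(OC)c2)O1 | intermediate
12 | (3S,4R)-3-[4-(benzyloxy)-3-methoxybenzyl]-4-{(R)-[4-(benzyloxy)-3-methoxyphenyl](hydroxy)methyl}-3-hydroxyoxolan-2-one | COc1cc(C[C@@]2(O)C(=O)OC[C@@H]2[C@@H](O)c2ccc(OCc3ccccc3)c(OC)c2)ccc1OCc1ccccc1 | intermediate
13 | (3S,4R)-3-hydroxy-3-(4-hydroxy-3-methoxybenzyl)-4-[(R)-hydroxy(4-hydroxy-3-methoxyphenyl)methyl]oxolan-2-one (CNP0352022.1) | COc1cc(C[C@@]2(O)C(=O)OC[C@@H]2[C@@H](O)c2ccc(O)c(OC)c2)ccc1O | target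

**Step count**
Total steps: 6. Longest linear sequence: 6 (1 → 3 → 5 → 8 → 10 → 12 → 13).

**Three steps most likely to fail**

Step 2 (proposed new annulation). Risks are the low electrophilicity of the electron-rich aldehyde, enal self-annulation, and unproven cis and enantioselectivity. The fallback uses known enamine catalysis, sets out from 4 and returns at 5. L-Proline (20 mol%, DMF, 4 °C) catalyses the anti-selective cross-aldol addition of commercial methyl 4-oxobutanoate to 4, giving methyl (3S,4R)-4-[4-(benzyloxy)-3-methoxyphenyl]-3-formyl-4-hydroxybutanoate F1. NaBH4 (MeOH, −20 °C) reduces the aldehyde to the diol methyl (3R,4R)-4-[4-(benzyloxy)-3-methoxyphenyl]-4-hydroxy-3-(hydroxymethyl)butanoate F2. TBSCl/imidazole (CH2Cl2, 0 °C) silylates the primary hydroxyl to give methyl (3R,4R)-4-[4-(benzyloxy)-3-methoxyphenyl]-3-({[tert-butyl(dimethyl)silyl]oxy}methyl)-4-hydroxybutanoate F3. Catalytic PPTS in warm toluene closes the lactone on the benzylic hydroxyl and gives 5.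

Step 4 (reductive α-hydroxylation). Risks are H-atom transfer to the wrong alkene carbon (benzylic radical, β-oxygenation) or incomplete facial selectivity in the radical trapping. The fallback replaces the radical path by conjugate reduction and enolate oxidation, sets out from 8 and returns at 10. Copper hydride conjugate reduction (Cu(OAc)2·H2O, 1,2-bis(diphenylphosphino)benzene, PMHS, t-BuOH, toluene) gives (4R,5R)-3-[4-(benzyloxy)-3-methoxybenzyl]-5-[4-(benzyloxy)-3-methoxyphenyl]-4-({[tert-butyl(dimethyl)silyl]oxy}methyl)oxolan-2-one F4 (C3 epimers, inconsequential). The potassium enolate (KHMDS, THF, −78 °C) is then hydroxylated with 2-(phenylsulfonyl)-3-phenyloxaziridine (Davis reagent) anti to the C4 substituent, the sense established for lignan lactone enolates, to give 10.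

Step 6 (hydrogenolysis). The risk is loss of the benzylic C7–OH once the para-phenol is unmasked. The fallback removes the benzylic C–O bond before hydrogenation and restores it under catalyst control, sets out from 12 and returns at 13. Dess–Martin periodinane (NaHCO3, CH2Cl2) oxidises the secondary benzylic alcohol to (3S,4S)-3-[4-(benzyloxy)-3-methoxybenzyl]-4-[4-(benzyloxy)-3-methoxybenzoyl]-3-hydroxyoxolan-2-one F5. Hydrogenolysis (H2, Pd/C, EtOAc) gives (3S,4S)-3-hydroxy-3-(4-hydroxy-3-methoxybenzyl)-4-(4-hydroxy-3-methoxybenzoyl)oxolan-2-one F6. Noyori asymmetric transfer hydrogenation (RuCl[(R,R)-TsDPEN](p-cymene), HCO2H/Et3N) then sets the (R)-carbinol and gives 13.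

Further compounds
F1 | step 2 | methyl (3S,4R)-4-[4-(benzyloxy)-3-methoxyphenyl]-3-formyl-4-hydroxybutanoate | COC(=O)C[C@H](C=O)[C@@H](O)c1ccc(OCc2ccccc2)c(OC)c1
F2 | step 2 | methyl (3R,4R)-4-[4-(benzyloxy)-3-methoxyphenyl]-4-hydroxy-3-(hydroxymethyl)butanoate | COC(=O)C[C@H](CO)[C@@H](O)c1ccc(OCc2ccccc2)c(OC)c1
F3 | step 2 | methyl (3R,4R)-4-[4-(benzyloxy)-3-methoxyphenyl]-3-({[tert-butyl(dimethyl)silyl]oxy}methyl)-4-hydroxybutanoate | COC(=O)C[C@H](CO[Si](C)(C)C(C)(C)C)[C@@H](O)c1ccc(OCc2ccccc2)c(OC)c1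
F4 | step 4 | (4R,5R)-3-[4-(benzyloxy)-3-methoxybenzyl]-5-[4-(benzyloxy)-3-methoxyphenyl]-4-({[tert-butyl(dimethyl)silyl]oxy}methyl)oxolan-2-one (C3 epimers) | O=C1C(Cc2ccc(OCc3ccccc3)c(OC)c2)[C@H](CO[Si](C)(C)C(C)(C)C)[C@H](c2ccc(OCc3ccccc3)c(OC)c2)O1
F5 | step 6 | (3S,4S)-3-[4-(benzyloxy)-3-methoxybenzyl]-4-[4-(benzyloxy)-3-methoxybenzoyl]-3-hydroxyoxolan-2-one | COc1cc(C[C@@]2(O)C(=O)OC[C@@H]2C(=O)c2ccc(OCc3ccccc3)c(OC)c2)ccc1OCc1ccccc1
F6 | step 6 | (3S,4S)-3-hydroxy-3-(4-hydroxy-3-methoxybenzyl)-4-(4-hydroxy-3-methoxybenzoyl)oxolan-2-one | COc1cc(C[C@@]2(O)C(=O)OC[C@@H]2C(=O)c2ccc(O)c(OC)c2)ccc1O
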